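C4–C4a and O1–C8a/C8–CHO are the skeletal cuts. The retrosynthesis first removes the palmitate C–O bond, then the C2' carbonyl oxygen (side chain C1'–C4' counted from C2, back to the 4-methylpent-3-enyl chain of linalool), then O1–C8a and C8–CHO together, and last C4–C4a.
Enabling feature: on the benzene ring (ring A) of the chroman, the ether oxygen O1 sits on C8a and the formyl carbon on the neighbouring C8. These two ortho carbons are the two ends of a C8–C8a aryne, and the chain C4a–C4–C3–C2–O lets the oxygen reach C8a only.
Forward order: ring A is bought as 2-chloro-5-methoxybenzoic acid, then brominated and reduced. A B-alkyl Suzuki coupling attaches linalool (C4–C4a), and the pyran ring (ring B) closes in the aryne cascade, which also installs the aldehyde. Esterification follows, and the side chain is oxidised last.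
Stereochemistry: the only stereocentre, C2, is the carbinol carbon of (R)-linalool, and none of its four bonds is ever broken. The enone contains a β-aryloxy ketone that could open by a retro-oxa-Michael reaction under base, so it is unveiled only in the final, non-basic step.
No protecting group is used; the C7 benzylic alcohol passes through the key step as its lithium alkoxide.

Key step: step 4

Assumption: the o-(hydroxymethyl)benzaldehyde formed in the key step is drawn in its open form and is taken to equilibrate freely with its lactol tautomer; commercial (R)-(−)-linalool sets the enantiomeric purity of all later compounds.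
Note: the R/S descriptor of the quaternary carbon changes along the route only because CIP ranks change; the spatial arrangement stays the same throughout.

Step 1
Reactants: 1 2-chloro-5-methoxybenzoic acid
Product: 2 4-bromo-2-chloro-5-methoxybenzoic acid
Conditions: Br2 (1.1 equiv), AcOH, rt to 50 °C
Reagents that add atoms: bromine, BrBr
Why: Electrophilic aromatic bromination is steered by the methoxy group, whose para position carries chlorine and whose other ortho position (C6, benzoic acid numbering) is squeezed between OMe and CO2H, so bromine should enter at C4.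

Step 2
Reactants: 2 4-bromo-2-chloro-5-methoxybenzoic acid
Product: 3 (4-bromo-2-chloro-5-methoxyphenyl)methanol
Conditions: BH3·THF, THF, 0 °C to rt; aqueous work-up
Reagents that add atoms: none
Why: Borane reduction of a carboxylic acid proceeds chemoselectively through an acyloxyborane and leaves both aryl halides and the aryl methyl ether untouched.

Step 3
Reactants: 3 (4-bromo-2-chloro-5-methoxyphenyl)methanol; 4 (R)-(−)-linalool, (3R)-3,7-dimethylocta-1,6-dien-3-ol
Product: 6 (3R)-1-[5-chloro-4-(hydroxymethyl)-2-methoxyphenyl]-3,7-dimethyloct-6-en-3-ol, via B-alkyl-9-BBN adduct 5 (not isolated)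
Conditions: 4, 9-BBN, THF, 0 °C to rt; then 3, PdCl2(dppf) (5 mol %), 3 M aq NaOH, THF, 65 °C
Reagents that add atoms: 9-BBN-H, [H]B1C2CCCC1CCC2 (its boron cage is present in 5 only)
Why: 9-BBN hydroborates the monosubstituted vinyl group far faster than the trisubstituted alkene and places boron on the terminal carbon, and in the B-alkyl Suzuki–Miyaura coupling zerovalent palladium inserts into C–Br and not C–Cl, so the C4–C4a bond forms without touching the carbinol stereocentre.

Step 4
Reactants: 6 (3R)-1-[5-chloro-4-(hydroxymethyl)-2-methoxyphenyl]-3,7-dimethyloct-6-en-3-ol; 7 N,N-dimethylformamide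
Product: 11 (2R)-7-(hydroxymethyl)-5-methoxy-2-methyl-2-(4-methylpent-3-en-1-yl)chroman-8-carbaldehyde, via dilithium dialkoxide 8 (not isolated), via C8–C8a aryne 9 (not isolated), via C8 aryllithium 10 (not isolated)
Conditions: n-BuLi (2.0 equiv), THF, −78 °C; lithium 2,2,6,6-tetramethylpiperidide (LiTMP, 3 equiv, from the amine and n-BuLi), −78 to −10 °C; DMF (excess), −78 to 0 °C; aq NH4Cl
Reagents that add atoms: DMF 7, CN(C)C=O (formyl carbon and oxygen); n-BuLi, [Li]CCCC, and LiTMP, [Li]N1C(C)(C)CCCC1(C)C (lithium in 8, 9 and 10 only)
Why: n-BuLi first turns both hydroxyl groups into lithium alkoxides (8), LiTMP then removes H8a, the only hydrogen ortho to chlorine and the most acidic ring hydrogen, and loss of LiCl on warming gives aryne 9, whose C8a is attacked by the tertiary alkoxide so that the charge ends on C8 as aryllithium 10, which DMF formylates. The closest known reaction type is the anionic benzyne cyclisation of haloarenes that carry a tethered alkoxide or amide nucleophile, run with an electrophilic quench of the aryllithium formed. Ring B closes by 6-exo-dig nucleophilic addition (O1 to C8a, with C8 left outside the new ring), assisted by the geminal substitution at C2. No stereocentre is created, and since the C2–O bond is never broken the configuration of linalool passes unchanged into the chroman. Regiocontrol is needed twice: only one aryne can form because the second position ortho to chlorine (C7) is substituted, and only C8a can be reached because the three-carbon tether from C4a would have to span a meta bridge to reach C8, while metalation at C6 is disfavoured (the C5 methoxy methyl is turned towards H6 by the C4 chain), reversible through the amine and followed by no elimination. The C7 alcohol is left unprotected on purpose, because CH2OLi has no acidic ether hydrogens for Wittig rearrangement or proton transfer to C8 and no silyl group for retro-Brook migration, cannot reach the aryne, and chelates the C8 lithium together with O1, and alkoxide formation with n-BuLi plus excess LiTMP keeps low the amount of free amine that could protonate 10.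

Step 5
Reactants: 11 (2R)-7-(hydroxymethyl)-5-methoxy-2-methyl-2-(4-methylpent-3-en-1-yl)chroman-8-carbaldehyde; 12 palmitoyl chloride (hexadecanoyl chloride)
Product: 13 [(2R)-8-formyl-5-methoxy-2-methyl-2-(4-methylpent-3-en-1-yl)chroman-7-yl]methyl hexadecanoate
Conditions: 12 (1.05 equiv), Et3N, DMAP (cat.), CH2Cl2, 0 °C
Reagents that add atoms: palmitoyl chloride 12, CCCCCCCCCCCCCCCC(=O)Cl
Why: DMAP-catalysed O-acylation of the primary benzylic alcohol should be fast, the electron-rich and doubly ortho-substituted aldehyde keeps the ring–chain equilibrium on the open side, and esterifying at this stage means that no base is needed once the base-labile β-aryloxy enone exists.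

Step 6
Reactants: 13 [(2R)-8-formyl-5-methoxy-2-methyl-2-(4-methylpent-3-en-1-yl)chroman-7-yl]methyl hexadecanoate
Product: 14 [(2S)-8-formyl-2-[4-hydroxy-4-methyl-3-(phenylselanyl)pentyl]-5-methoxy-2-methylchroman-7-yl]methyl hexadecanoate (both C3' epimers)
Conditions: N-(phenylselanyl)phthalimide (1.2 equiv), H2O (3 equiv), camphorsulfonic acid (cat.), CH2Cl2, rt
Reagents that add atoms: N-(phenylselanyl)phthalimide, O=C1c2ccccc2C(=O)N1[Se]c3ccccc3; water, O
Why: Electrophilic hydroxyselenation runs through a seleniranium ion that water opens at the tertiary carbon C4' (Markovnikov), which puts selenium on C3', and the new C3' centre forms as both epimers, which does not matter because it becomes sp2 in step 7.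

Step 7
Reactants: 14 [(2S)-8-formyl-2-[4-hydroxy-4-methyl-3-(phenylselanyl)pentyl]-5-methoxy-2-methylchroman-7-yl]methyl hexadecanoate
Product: 16 [(2S)-8-formyl-2-[(2E)-4-hydroxy-4-methylpent-2-en-1-yl]-5-methoxy-2-methylchroman-7-yl]methyl hexadecanoate, via selenoxide 15 (not isolated)
Conditions: mCPBA (1.0 equiv), CH2Cl2, −78 °C; then Et3N, −78 °C to rt
Reagents that add atoms: mCPBA, O=C(OO)c1cccc(Cl)c1 (its oxygen is present in 15 only)
Why: Oxidation of the selenide at −78 °C is far faster than any peracid attack on the electron-rich aldehyde, and the selenoxide syn-elimination can use only a C2' hydrogen because C4' carries none, so a single (E)-configured tertiary allylic alcohol should result.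

Step 8
Reactants: 16 [(2S)-8-formyl-2-[(2E)-4-hydroxy-4-methylpent-2-en-1-yl]-5-methoxy-2-methylchroman-7-yl]methyl hexadecanoate
Product: 17 [(2S)-8-formyl-5-methoxy-2-methyl-2-(4-methyl-2-oxopent-3-en-1-yl)chroman-7-yl]methyl hexadecanoate (target)
Conditions: [C5H5NH][CrO3Cl] (pyridinium chlorochromate, 3 equiv), 4 Å molecular sieves, CH2Cl2, rt
Reagents that add atoms: pyridinium chlorochromate, [O-][Cr](=O)(=O)Cl.c1cc[nH+]cc1 (the C2' carbonyl oxygen is delivered from chromium in the [3,3] shift, while the original C4' oxygen leaves with chromium)
Why: In the Babler–Dauben oxidative transposition the oxygen function is moved on chromium from C4' to C2' by a [3,3] shift and oxidised to the conjugated ketone in the same operation, under mildly acidic conditions that spare the ester and the aryl aldehyde and offer no base for a retro-oxa-Michael opening that would erode C2.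

Compound list
1 | 2-chloro-5-methoxybenzoic acid | COc1ccc(Cl)c(C(=O)O)c1 | starting material
2 | 4-bromo-2-chloro-5-methoxybenzoic acid | COc1cc(C(=O)O)c(Cl)cc1Br | intermediate
3 | (4-bromo-2-chloro-5-methoxyphenyl)methanol | COc1cc(CO)c(Cl)cc1Br | intermediate
4 | (R)-(−)-linalool, (3R)-3,7-dimethylocta-1,6-dien-3-ol | O[C@](C)(CCC=C(C)C)C=C | starting material
5 | (3S)-1-(9-borabicyclo[3.3.1]nonan-9-yl)-3,7-dimethyloct-6-en-3-ol | O[C@](C)(CCC=C(C)C)CCB1C2CCCC1CCC2 | intermediate
6 | (3R)-1-[5-chloro-4-(hydroxymethyl)-2-methoxyphenyl]-3,7-dimethyloct-6-en-3-ol | O[C@](C)(CCC=C(C)C)CCc1cc(Cl)c(CO)cc1OC | intermediate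
7 | N,N-dimethylformamide | CN(C)C=O | starting material
8 | dilithium dialkoxide of 6 (3R) | [Li]O[C@](C)(CCC=C(C)C)CCc1cc(Cl)c(CO[Li])cc1OC | intermediate
9 | C8–C8a aryne derived from 8 by loss of H8a and chloride, both alkoxides still lithiated (3R) | [Li]O[C@](C)(CCC=C(C)C)CCC1=C(OC)C=C(CO[Li])C#C1 | intermediate
10 | (2R)-8-lithio-5-methoxy-2-methyl-2-(4-methylpent-3-en-1-yl)chroman-7-ylmethanol lithium alkoxide | [Li]c1c(CO[Li])cc(OC)c2c1O[C@](C)(CCC=C(C)C)CC2 | intermediate
11 | (2R)-7-(hydroxymethyl)-5-methoxy-2-methyl-2-(4-methylpent-3-en-1-yl)chroman-8-carbaldehyde | O=Cc1c(CO)cc(OC)c2c1O[C@](C)(CCC=C(C)C)CC2 | intermediate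
12 | palmitoyl chloride (hexadecanoyl chloride) | CCCCCCCCCCCCCCCC(=O)Cl | starting material
13 | [(2R)-8-formyl-5-methoxy-2-methyl-2-(4-methylpent-3-en-1-yl)chroman-7-yl]methyl hexadecanoate | CCCCCCCCCCCCCCCC(=O)OCc1cc(OC)c2c(c1C=O)O[C@](C)(CCC=C(C)C)CC2 | intermediate
14 | [(2S)-8-formyl-2-[4-hydroxy-4-methyl-3-(phenylselanyl)pentyl]-5-methoxy-2-methylchroman-7-yl]methyl hexadecanoate, both C3' epimers | CCCCCCCCCCCCCCCC(=O)OCc1cc(OC)c2c(c1C=O)O[C@](C)(CCC([Se]c3ccccc3)C(C)(C)O)CC2 | intermediate
15 | selenoxide of 14 (2S; C3' and Se unassigned) | CCCCCCCCCCCCCCCC(=O)OCc1cc(OC)c2c(c1C=O)O[C@](C)(CCC([Se](=O)c3ccccc3)C(C)(C)O)CC2 | intermediate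
16 | [(2S)-8-formyl-2-[(2E)-4-hydroxy-4-methylpent-2-en-1-yl]-5-methoxy-2-methylchroman-7-yl]methyl hexadecanoate | CCCCCCCCCCCCCCCC(=O)OCc1cc(OC)c2c(c1C=O)O[C@](C)(C/C=C/C(C)(C)O)CC2 | intermediate
17 | [(2S)-8-formyl-5-methoxy-2-methyl-2-(4-methyl-2-oxopent-3-en-1-yl)chroman-7-yl]methyl hexadecanoate | CCCCCCCCCCCCCCCC(=O)OCc1cc(OC)c2c(c1C=O)O[C@](C)(CC(=O)C=C(C)C)CC2 | target

Total step count: 8. Longest linear sequence: 8 steps (1 to 17); linalool 4 enters unmodified at step 3.

Steps most likely to fail

Step 4. The ring may close while the C8 aryllithium is lost by proton transfer from tetramethylpiperidine before DMF arrives, so that the formyl group is not installed. The fallback makes the two bonds in separate operations. Setting out from 6, the same base-induced aryne cyclisation is run without an electrophile and quenched with water. This should give [(2R)-5-methoxy-2-methyl-2-(4-methylpent-3-en-1-yl)chroman-7-yl]methanol F1. F1 then undergoes directed ortho-metalation with n-BuLi and TMEDA in Et2O at 0 °C, which is irreversible because no amine of comparable acidity is present. The CH2OLi group and the in-plane lone pair of the ring oxygen O1 converge on C8, whereas H6 is shielded by the methoxy methyl group. This regenerates 10, and DMF brings the sequence back to 11.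

Step 8. Ionisation or dehydration of the tertiary allylic alcohol by the acidic chromium reagent, or a sluggish [3,3] shift in this acyclic system, may outrun the oxidation. The fallback separates transposition from oxidation. Setting out from 16, catalytic Ph3SiOReO3 in Et2O at low temperature equilibrates the tertiary alcohol with the more stable secondary allylic alcohol bearing the trisubstituted alkene. That alcohol is [(2S)-8-formyl-2-(2-hydroxy-4-methylpent-3-en-1-yl)-5-methoxy-2-methylchroman-7-yl]methyl hexadecanoate F2 (both C2' epimers). Neutral MnO2 in CH2Cl2 then oxidises F2 to 17.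

Step 3. The free tertiary hydroxyl group may bind boron internally and slow transmetalation, so that protodeboronation and reduction of the aryl bromide take over. The fallback forms the C4–C4a bond by a Mizoroki–Heck reaction. Setting out from 3 and 4, Pd(OAc)2, P(o-tol)3 and Et3N in MeCN at 90 °C arylate the terminal vinyl carbon. The carbinol carbon carries no hydrogen, so no isomerisation to a ketone can follow. The product should be (1E,3R)-1-[5-chloro-4-(hydroxymethyl)-2-methoxyphenyl]-3,7-dimethylocta-1,6-dien-3-ol F3. Diimide, generated from 2-nitrobenzenesulfonohydrazide and Et3N in CH2Cl2, reduces the disubstituted styrene double bond in preference to the trisubstituted one and leaves C–Cl intact, which returns to 6.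

Further compounds
F1 | step 4 | [(2R)-5-methoxy-2-methyl-2-(4-methylpent-3-en-1-yl)chroman-7-yl]methanol | OCc1cc(OC)c2c(c1)O[C@](C)(CCC=C(C)C)CC2
F2 | step 8 | [(2S)-8-formyl-2-(2-hydroxy-4-methylpent-3-en-1-yl)-5-methoxy-2-methylchroman-7-yl]methyl hexadecanoate, both C2' epimers | CCCCCCCCCCCCCCCC(=O)OCc1cc(OC)c2c(c1C=O)O[C@](C)(CC(O)C=C(C)C)CC2
F3 | step 3 | (1E,3R)-1-[5-chloro-4-(hydroxymethyl)-2-methoxyphenyl]-3,7-dimethylocta-1,6-dien-3-ol | O[C@](C)(CCC=C(C)C)/C=C/c1cc(Cl)c(CO)cc1OC
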